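I could not take more D out of these flasks than the J I put in, since the step that makes D spends one J for each D.

    L → 2 Q (k1 = 5.3 × 10⁻⁴ s⁻¹)
    E + Q ⇌ E.Q (K2 = 1.6 × 10⁶ M⁻¹, k2 = 1.0 × 10⁶ M⁻¹ s⁻¹)
    J + E.Q → D + Q (k3 = 1.4 × 10⁶ M⁻¹ s⁻¹)
    2 Q → Q2 (k4 = 8.9 × 10⁷ M⁻¹ s⁻¹)
    D → Z (k5 = 5.1 × 10⁻⁶ s⁻¹)

| flask | E | J | L | time | remark |
|---|---|---|---|---|---|
| blue | 0.050 M (fed, over 20.0 min) | 0.0350 M | 5.0 mM | 40 min | all but E at the start; E goes in evenly over 20.0 min, the run ends at 40 min |
| ochre | 0.050 M | 0.0350 M | 5.0 mM |  | a single well-mixed tank run continuously and read at steady state, 40 min in it on average |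
| teal | 0.050 M | 0.0350 M (fed, over 20.0 min) | 5.0 mM | 40 min | all but J at the start; J goes in evenly over 20.0 min, the run ends at 40 min |
| green | 0.050 M | 0.0350 M | 5.0 mM | 40 min | a closed flask charged with all of it at once and left for 40 min |

- a doubled species enters its step squared and goes two at a time
- the stated concentrations are those of everything mixed, before any reaction; amounts are the same in each set-up
- the feed brings no volume worth counting
- run time (blue): 40 min

- the set-up with the highest amount of D at the outlet or at the end, in percent of the E put in ("none" if the first two lie within 2 percentage points) (blue / ochre / teal / green / none)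
- amount of D at the outlet or at the end, in percent of the E put in, blue
- amount of D at the outlet or at the end, in percent of the E put in, ochre
- amount of D at the outlet or at the end, in percent of the E put in, teal
- amount of D at the outlet or at the end, in percent of the E put in, green

I began with the chain step by itself, where J meets E.Q and gives D and Q back. Each turn spends one J and one E, and J stood at 0.0350 M against 0.050 M of E, so J was the limiting reagent. I called the J charged divided by the E charged the ceiling, 70.0 %, and D could not pass it.

Then I added the making and the loss of Q. With L at its starting level, and Q going as fast as L made it, [Q] came to 1.73 × 10⁻⁷ M. So I gave a molecule of E about 5.80 s, much shorter than 20.0 min, and I took the ceiling as reached in each set-up. In blue, the feed had brought as much E as there was J after 14.0 min. In teal, J reacted as it came, over 20.0 min.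

Last I added the loss of D to Z. Its half-life of 38 h is long against 40 min, and its rate, k5[D], integrates to a share exp(−k5 t) left after age t. Green's D was made at the start, so it aged the whole 40 min and gave 69.1 %. Blue's D was made evenly over 14.0 min, and its mean age gave 69.3 %. Teal's mean age gave 69.4 %. In the ochre tank I divided by 1 + k5 t instead, with t the average stay, and got 69.2 %. The gap between my first two, teal and blue, was 0.100 percentage points, less than 2 points, so I answered none.

The forecast gave 69.3 % for blue, 69.1 % for ochre, 69.4 % for teal and 69.2 % for green, and so none, holding that “essentially all J becomes D”. It differed from mine on green and ochre: it had 69.2 % and 69.1 %, where I had 69.1 % and 69.2 %.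

The flasks gave 69.3 % for blue, 69.2 % for ochre, 69.4 % for teal and 69.1 % for green, so the answer was none. With the loss of D to Z struck out, green gave 70.0 %, which is the ceiling of 70.0 %. A neighbour of green charged with 0.014 M of J had a ceiling of 28.0 %, and the same ageing over 40 min brought my figure to 27.7 %. That neighbour gave 27.7 %.

All constants are those of an exercise; the flask was simulated.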